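**Plan**

- Ring numbering: C1 and C3 carry OH, C5 carries the chain C1'–C17' (C8'=C9' Z, C16' S). The retrosynthesis first restores a carboxyl group on C4 and a silyl ether on the C16' oxygen, then cuts the ring bond C4–C5 (aldol aromatization in reverse) to unfold the arene into a β,δ-diketo-dioxinone.
- The next cuts are C5–C6 (Claisen disconnection between the fatty acyl carbon and a keto-dioxinone), C1–C2 (acetylation of trimethyldioxinone) and the glycosidic C–O bond of a sophorolipid.
- Enabling feature: ring carbon C5 together with C1'–C17' is the unbroken eighteen-carbon skeleton of (9Z,17S)-17-hydroxyoctadec-9-enoic acid, its carboxyl carbon being C5. Only C1, C2, C3, C4 and C6 are missing; C2–C4 come from the dioxinone and C1/C6 from acetyl chloride, and the dioxinone carbonyl that activates C4 leaves as CO2.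
- Forward order: chain released from the glycolipid and silylated, then Weinreb amide, then C-acylation of the keto-dioxinone dianion (C5–C6), then the single ring closure (C4–C5), then decarboxylation and desilylation.
- Stereochemistry: the S carbinol and the Z-alkene are both taken intact from the fermentation product; no stereocenter is created or touched.

Key step: step 6

Remark on the chemistry (assumption): commercial sophorolipid from Starmerella bombicola is a mixture of lactonic and open-chain, partly acetylated glycolipids whose aglycone is mainly (9Z,17S)-17-hydroxyoctadec-9-enoic acid. It is drawn as the deacetylated acid 1, and all forms should converge on ester 2 in step 1. Minor saturated or shorter-chain homologues are to be removed at the stage of 2, if necessary on AgNO3-impregnated silica.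

**Step 1**
Reactants: 1 sophorolipid, (9Z,17S)-17-(β-sophorosyloxy)octadec-9-enoic acid
Product: 2 methyl (9Z,17S)-17-hydroxyoctadec-9-enoate
Conditions: 1.25 M HCl in MeOH, reflux; NaHCO3 work-up; SiO2 chromatography
Reagents that add atoms: methanol, `CO`
Why: Acid-catalysed methanolysis should cleave both β-glucosidic acetals at the anomeric C–O bond (transglycosylation to methyl glucoside) and esterify or transesterify the carboxyl terminus (Fischer esterification), so the C17–O bond is never broken and the S carbinol and the isolated Z-alkene are delivered unchanged.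

**Step 2**
Reactants: 2 methyl (9Z,17S)-17-hydroxyoctadec-9-enoate
Product: 3 methyl (9Z,17S)-17-[(tert-butyldimethylsilyl)oxy]octadec-9-enoate
Conditions: TBSCl, imidazole, DMF, rt
Reagents that add atoms: tert-butyldimethylsilyl chloride, `CC(C)(C)[Si](C)(C)Cl`
Why: Imidazole-promoted silylation of a secondary alcohol with TBSCl in DMF is standard and masks the only protic site before the organometallic and enolate steps.

**Step 3**
Reactants: 3 methyl (9Z,17S)-17-[(tert-butyldimethylsilyl)oxy]octadec-9-enoate
Product: 4 (9Z,17S)-17-[(tert-butyldimethylsilyl)oxy]-N-methoxy-N-methyloctadec-9-enamide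
Conditions: MeNH(OMe)·HCl, iPrMgCl, THF, −20 → 0 °C; sat. aq. NH4Cl
Reagents that add atoms: N,O-dimethylhydroxylamine hydrochloride, `CNOC.Cl`
Why: The chloromagnesium amide formed from MeNH(OMe)·HCl and iPrMgCl should convert the unhindered methyl ester directly into the Weinreb amide (ester aminolysis) at low temperature, where neither the silyl ether nor the alkene reacts.

**Step 4**
Reactants: 5 2,2,6-trimethyl-4H-1,3-dioxin-4-one; 6 acetyl chloride
Product: 8 2,2-dimethyl-6-(2-oxopropyl)-4H-1,3-dioxin-4-one, via lithium dienolate 7 (not isolated)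
Conditions: 5 (2 equiv.), LiN(SiMe3)2 (2 equiv.), THF, −78 °C; then 6 (1 equiv.), −78 °C; sat. aq. NH4Cl
Reagents that add atoms: none
Why: Kinetic deprotonation of the 6-methyl group gives the vinylogous lithium enolate, which is C-acylated at its γ-carbon by acetyl chloride (vinylogous Claisen-type acylation); two equivalents of enolate are used because the more acidic β-keto product consumes one.

**Step 5**
Reactants: 8 2,2-dimethyl-6-(2-oxopropyl)-4H-1,3-dioxin-4-one; 4 (9Z,17S)-17-[(tert-butyldimethylsilyl)oxy]-N-methoxy-N-methyloctadec-9-enamide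
Product: 10 6-[(12Z,20S)-20-[(tert-butyldimethylsilyl)oxy]-2,4-dioxohenicos-12-en-1-yl]-2,2-dimethyl-4H-1,3-dioxin-4-one, via dilithium dianion 9 (not isolated)
Conditions: 8 (2.5 equiv.), LiN(iPr)2 (5 equiv.), THF, −78 °C; then 4, −78 → −40 °C; sat. aq. NH4Cl; short SiO2 plug, used at once
Reagents that add atoms: none
Why: Double deprotonation of 8 gives a dianion whose terminal, less stabilized carbon is the most nucleophilic site and should add to the Weinreb amide (crossed Claisen condensation of a β-dicarbonyl dianion), the chelated tetrahedral adduct preventing over-addition until the aqueous quench.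

**Step 6**
Reactants: 10 6-[(12Z,20S)-20-[(tert-butyldimethylsilyl)oxy]-2,4-dioxohenicos-12-en-1-yl]-2,2-dimethyl-4H-1,3-dioxin-4-one
Product: 13 5-[(8Z,16S)-16-[(tert-butyldimethylsilyl)oxy]heptadec-8-en-1-yl]-7-hydroxy-2,2-dimethyl-4H-1,3-benzodioxin-4-one, via aldol adduct 11 (not isolated), via cyclohexadienone 12 (not isolated)
Conditions: Et3N (3 equiv.), CH2Cl2, rt
Reagents that add atoms: none
Why: Et3N should reversibly deprotonate the doubly activated methylene between the dioxinone and the central ketone of 10, and the cross-conjugated dienolate then attacks the distal chain ketone (the former fatty-acid C1) through dioxinone C5 to give aldol 11, which loses water by an E1cB path to dienone 12 and tautomerizes to the phenol 13 under the drive of aromaticity. The closest known reaction type is the amine-mediated aldol aromatization of β,δ-diketo-dioxinones to acetonide-masked β-resorcylates, the laboratory counterpart of the polyketide folding used by alkylresorcinol synthases. The one new ring, the carbocycle, closes in a 6-(enolexo)-exo-trig mode by forming the bond between dioxinone C5 and the ketone carbon that becomes the chain-bearing arene carbon. No stereocenter is created in 13, since the two sp3 centers of 11 are erased on aromatization, and the S carbinol and the Z-alkene lie far from any acidic site and are inert to a tertiary amine at room temperature. The step needs C-cyclization onto the distal ketone in preference to O-acylation to a 2-pyranone, and this is secured by keeping the carboxyl terminus locked as the dioxinone, which releases an acylating ketene only on heating. Regiochemistry is fixed by ring size, because among the possible enolate–carbonyl pairings only C5 with the distal ketone closes a six-membered ring.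

**Step 7**
Reactants: 13 5-[(8Z,16S)-16-[(tert-butyldimethylsilyl)oxy]heptadec-8-en-1-yl]-7-hydroxy-2,2-dimethyl-4H-1,3-benzodioxin-4-one
Product: 15 5-[(8Z,16S)-16-[(tert-butyldimethylsilyl)oxy]heptadec-8-en-1-yl]benzene-1,3-diol, via resorcylic acid 14 (not isolated)
Conditions: 6 M aq. NaOH, MeOH, 110 °C (sealed tube, argon); then 1 M HCl to pH 3 at 0 °C
Reagents that add atoms: none
Why: Hydroxide opens the aryl acylal of the benzodioxinone with loss of acetone to the 2,4-dihydroxy-6-alkylbenzoate, and such β-resorcylic acids decarboxylate readily by ipso-protonation on heating (saponification–decarboxylation as practised on olivetolate-type esters), while the secondary silyl ether and the isolated alkene should tolerate alkali.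

**Step 8**
Reactants: 15 5-[(8Z,16S)-16-[(tert-butyldimethylsilyl)oxy]heptadec-8-en-1-yl]benzene-1,3-diol
Product: 16 Hansfordiol E, 5-[(8Z,16S)-16-hydroxyheptadec-8-en-1-yl]benzene-1,3-diol
Conditions: HF·pyridine, THF/pyridine, 0 °C → rt
Reagents that add atoms: none
Why: Fluoride-induced cleavage of the Si–O bond by HF·pyridine (silyl ether deprotection) is mild, non-basic and non-oxidizing, so the air-sensitive resorcinol, the Z-alkene and the carbinol configuration (its C–O bond is not touched) should be preserved.

**Compound list**

1 | sophorolipid, (9Z,17S)-17-(β-sophorosyloxy)octadec-9-enoic acid (deacetylated open-chain form) | `C[C@H](O[C@@H]1O[C@H](CO)[C@@H](O)[C@H](O)[C@H]1O[C@@H]1O[C@H](CO)[C@@H](O)[C@H](O)[C@H]1O)CCCCCC/C=C\CCCCCCCC(=O)O` | starting material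
2 | methyl (9Z,17S)-17-hydroxyoctadec-9-enoate | `C[C@H](O)CCCCCC/C=C\CCCCCCCC(=O)OC` | intermediate
3 | methyl (9Z,17S)-17-[(tert-butyldimethylsilyl)oxy]octadec-9-enoate | `C[C@H](O[Si](C)(C)C(C)(C)C)CCCCCC/C=C\CCCCCCCC(=O)OC` | intermediate
4 | (9Z,17S)-17-[(tert-butyldimethylsilyl)oxy]-N-methoxy-N-methyloctadec-9-enamide | `C[C@H](O[Si](C)(C)C(C)(C)C)CCCCCC/C=C\CCCCCCCC(=O)N(C)OC` | intermediate
5 | 2,2,6-trimethyl-4H-1,3-dioxin-4-one | `CC1=CC(=O)OC(C)(C)O1` | starting material
6 | acetyl chloride | `CC(=O)Cl` | starting material
7 | lithium 2,2-dimethyl-6-methylidene-6H-1,3-dioxin-4-olate (lithium dienolate of 5, formed in the flask in step 4) | `[Li+].C=C1C=C([O-])OC(C)(C)O1` | intermediate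
8 | 2,2-dimethyl-6-(2-oxopropyl)-4H-1,3-dioxin-4-one | `CC(=O)CC1=CC(=O)OC(C)(C)O1` | intermediate
9 | dilithium dianion of 8 (bis-enolate, formed in the flask in step 5) | `[Li+].[Li+].C=C([O-])C=C1C=C([O-])OC(C)(C)O1` | intermediate
10 | 6-[(12Z,20S)-20-[(tert-butyldimethylsilyl)oxy]-2,4-dioxohenicos-12-en-1-yl]-2,2-dimethyl-4H-1,3-dioxin-4-one | `C[C@H](O[Si](C)(C)C(C)(C)C)CCCCCC/C=C\CCCCCCCC(=O)CC(=O)CC1=CC(=O)OC(C)(C)O1` | intermediate
11 | aldol adduct, 5-[(8Z,16S)-16-[(tert-butyldimethylsilyl)oxy]heptadec-8-en-1-yl]-5-hydroxy-2,2-dimethyl-4a,5-dihydro-4H-1,3-benzodioxine-4,7(6H)-dione (C4a and C5 unassigned, formed in the flask in step 6) | `C[C@H](O[Si](C)(C)C(C)(C)C)CCCCCC/C=C\CCCCCCCC1(O)CC(=O)C=C2OC(C)(C)OC(=O)C12` | intermediate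
12 | cyclohexadienone, 5-[(8Z,16S)-16-[(tert-butyldimethylsilyl)oxy]heptadec-8-en-1-yl]-2,2-dimethyl-4H-1,3-benzodioxine-4,7(6H)-dione (keto tautomer of 13, formed in the flask in step 6) | `C[C@H](O[Si](C)(C)C(C)(C)C)CCCCCC/C=C\CCCCCCCC1=C2C(=O)OC(C)(C)OC2=CC(=O)C1` | intermediate
13 | 5-[(8Z,16S)-16-[(tert-butyldimethylsilyl)oxy]heptadec-8-en-1-yl]-7-hydroxy-2,2-dimethyl-4H-1,3-benzodioxin-4-one | `C[C@H](O[Si](C)(C)C(C)(C)C)CCCCCC/C=C\CCCCCCCc1cc(O)cc2OC(C)(C)OC(=O)c12` | intermediate
14 | 2,4-dihydroxy-6-[(8Z,16S)-16-[(tert-butyldimethylsilyl)oxy]heptadec-8-en-1-yl]benzoic acid (present as its sodium salt in the flask in step 7) | `C[C@H](O[Si](C)(C)C(C)(C)C)CCCCCC/C=C\CCCCCCCc1cc(O)cc(O)c1C(=O)O` | intermediate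
15 | 5-[(8Z,16S)-16-[(tert-butyldimethylsilyl)oxy]heptadec-8-en-1-yl]benzene-1,3-diol | `C[C@H](O[Si](C)(C)C(C)(C)C)CCCCCC/C=C\CCCCCCCc1cc(O)cc(O)c1` | intermediate
16 | Hansfordiol E, 5-[(8Z,16S)-16-hydroxyheptadec-8-en-1-yl]benzene-1,3-diol | `C[C@H](O)CCCCCC/C=C\CCCCCCCc1cc(O)cc(O)c1` | target

**Step count and risks**

Total step count: 8. Longest linear sequence: 7 steps (steps 1, 2, 3, 5, 6, 7 and 8, from sophorolipid 1); step 4 is a one-step branch that joins at step 5.

Steps most likely to fail:

Step 5. Proton transfer from the α-methylene of amide 4 to the strongly basic dianion, self-condensation of the keto-dioxinone, and premature cyclization of the sensitive product during isolation may all erode conversion. The fallback replaces the Claisen acylation by an aldol addition followed by oxidation. It sets out from compound 4, which is reduced with iBu2AlH in THF at −78 °C to (9Z,17S)-17-[(tert-butyldimethylsilyl)oxy]octadec-9-enal F1. Dianion 9 (from 8 and LiN(iPr)2 as in step 5) should add to this far more electrophilic aldehyde at −78 °C through its terminal carbon to give 6-[(12Z,20S)-20-[(tert-butyldimethylsilyl)oxy]-4-hydroxy-2-oxohenicos-12-en-1-yl]-2,2-dimethyl-4H-1,3-dioxin-4-one F2 as a mixture of carbinol epimers, which is of no consequence. Oxidation of the β-hydroxy ketone with Dess–Martin periodinane in CH2Cl2 at 0 °C then comes back to the route at compound 10.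

Step 6. The aldol may stall before dehydration, or loss of acetone from the dioxinone followed by O-acylation may divert material to a pyranone. The fallback makes the ketene pathway productive and cyclizes an open-chain ester. It sets out from compound 10, which is heated in toluene at 110 °C in a sealed tube with excess methanol. Retro-[4+2] loss of acetone should give the acylketene (15Z,23S)-23-[(tert-butyldimethylsilyl)oxy]tetracosa-1,15-diene-1,3,5,7-tetrone F3, which is trapped at once by methanol as methyl (15Z,23S)-23-[(tert-butyldimethylsilyl)oxy]-3,5,7-trioxotetracos-15-enoate F4. Treatment with Cs2CO3 in MeOH at rt and then acetic acid should effect the same C4–C5 aldol closure and aromatization on the open-chain triketo ester, giving methyl 2,4-dihydroxy-6-[(8Z,16S)-16-[(tert-butyldimethylsilyl)oxy]heptadec-8-en-1-yl]benzoate F5. Saponification and decarboxylation of this ester under the conditions of step 7 (through acid 14) comes back to the route at compound 15.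

Step 7. Incomplete decarboxylation, partial loss of the silyl ether and air oxidation of the electron-rich resorcinolate in hot alkali may lower the return. The fallback avoids hot hydroxide by ester exchange and neutral deallylation. It sets out from compound 13, which is opened with allyl alcohol and K2CO3 at 60 °C, with loss of acetone, to prop-2-en-1-yl 2,4-dihydroxy-6-[(8Z,16S)-16-[(tert-butyldimethylsilyl)oxy]heptadec-8-en-1-yl]benzoate F6. Pd(PPh3)4 (catalytic) with morpholine in THF at rt (Tsuji–Trost deallylation) should release acid 14 under neutral conditions. Warming 14 in toluene at 100 °C expels CO2 and comes back to the route at compound 15.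

**Further compounds**

F1 | step 5 | (9Z,17S)-17-[(tert-butyldimethylsilyl)oxy]octadec-9-enal | `C[C@H](O[Si](C)(C)C(C)(C)C)CCCCCC/C=C\CCCCCCCC=O`
F2 | step 5 | 6-[(12Z,20S)-20-[(tert-butyldimethylsilyl)oxy]-4-hydroxy-2-oxohenicos-12-en-1-yl]-2,2-dimethyl-4H-1,3-dioxin-4-one (both C4 epimers) | `C[C@H](O[Si](C)(C)C(C)(C)C)CCCCCC/C=C\CCCCCCCC(O)CC(=O)CC1=CC(=O)OC(C)(C)O1`
F3 | step 6 | (15Z,23S)-23-[(tert-butyldimethylsilyl)oxy]tetracosa-1,15-diene-1,3,5,7-tetrone (acylketene, transient) | `C[C@H](O[Si](C)(C)C(C)(C)C)CCCCCC/C=C\CCCCCCCC(=O)CC(=O)CC(=O)C=C=O`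
F4 | step 6 | methyl (15Z,23S)-23-[(tert-butyldimethylsilyl)oxy]-3,5,7-trioxotetracos-15-enoate | `C[C@H](O[Si](C)(C)C(C)(C)C)CCCCCC/C=C\CCCCCCCC(=O)CC(=O)CC(=O)CC(=O)OC`
F5 | step 6 | methyl 2,4-dihydroxy-6-[(8Z,16S)-16-[(tert-butyldimethylsilyl)oxy]heptadec-8-en-1-yl]benzoate | `C[C@H](O[Si](C)(C)C(C)(C)C)CCCCCC/C=C\CCCCCCCc1cc(O)cc(O)c1C(=O)OC`
F6 | step 7 | prop-2-en-1-yl 2,4-dihydroxy-6-[(8Z,16S)-16-[(tert-butyldimethylsilyl)oxy]heptadec-8-en-1-yl]benzoate | `C[C@H](O[Si](C)(C)C(C)(C)C)CCCCCC/C=C\CCCCCCCc1cc(O)cc(O)c1C(=O)OCC=C`
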